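**Strategy.** Everything rests on cutting C4a–C8a and C5–C6, which takes apart the benzene ring and the dihydropyran ring of the chroman together. The feature exploited is the ortho relationship, at the ring fusion, of oxygen-bearing C8a and carbon-bearing C4a. Because of it, the chain O1–C2–C3–C4 can tether C3 of a pyridazine (future C8a) to a methoxyalkyne (future C4a and C5). One thermal inverse-demand Diels–Alder reaction with loss of N2 then gives the pentasubstituted arene and the pyran, with C6–H, the C7 oxymethyl group and the C8 carboxyl carbon already in place. The precursor is a 3-(tert-alkoxy)pyridazine-4-carboxylate whose alkoxy group comes from (R)-linalool, the source of quaternary C2.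

Key step: step 10

Remarks on the chemistry:
- Commercial (R)-(−)-linalool of high enantiomeric purity is assumed. Its C3 has the spatial arrangement of C2 of the target, and no step makes or breaks a bond at this carbon. The descriptor changes from R to S in step 11 only because the oxidised side chain gains CIP rank.
- The C8 carboxyl group is carried as the ethyl ester, because diethyl mesoxalate is the commercial building block and an ethyl ester is less open to acyl transfer in step 9. The alkyl group is lost in step 13.
- From step 14 on the compound is a β-aryloxy ketone, so strongly basic media are avoided.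

**Step 1**
Reactants: 1 (R)-(−)-linalool, (3R)-3,7-dimethylocta-1,6-dien-3-ol
Product: 2 triethyl{[(3R)-3,7-dimethylocta-1,6-dien-3-yl]oxy}silane
Conditions: Et3SiOTf, 2,6-lutidine, CH2Cl2, −78 → 0 °C
Reagents that add atoms: triethylsilyl trifluoromethanesulfonate, CC[Si](CC)(CC)OS(=O)(=O)C(F)(F)F
Why: Silylation of a hindered tertiary alcohol with a silyl triflate and a non-nucleophilic pyridine base is routine O-protection; no bond to the stereocentre is touched, and the mask is needed because a free γ-iodo alkoxide in step 4 would close to an oxetane.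

**Step 2**
Reactants: 2 linalool triethylsilyl ether
Product: 4 (3R)-3,7-dimethyl-3-(triethylsilyloxy)oct-6-en-1-ol, via B-alkyl-9-BBN adduct 3 (not isolated)
Conditions: 9-BBN-H (0.5 M in THF, 1.3 equiv), 0 °C → rt; then 3 M aq. NaOH, 30% H2O2, 0 °C → rt
Reagents that add atoms: 9-borabicyclo[3.3.1]nonane, [H]B1C2CCCC1CCC2 (boron is kept only in 3); hydrogen peroxide, OO
Why: Brown hydroboration–oxidation: 9-BBN-H adds to a monosubstituted alkene far faster than to the trisubstituted prenyl alkene and places boron on the terminal carbon, so alkaline peroxide should give the primary alcohol with the stereocentre untouched.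

**Step 3**
Reactants: 4 primary alcohol
Product: 5 triethyl{[(3R)-1-iodo-3,7-dimethyloct-6-en-3-yl]oxy}silane
Conditions: I2, PPh3, imidazole, CH2Cl2, 0 °C → rt, dark
Reagents that add atoms: iodine, II
Why: Appel-type iodination (Garegg–Samuelsson conditions) converts the only free, primary hydroxyl by SN2 displacement of the oxyphosphonium ion, while imidazole keeps the medium neutral for the silyl ether and the alkene.

**Step 4**
Reactants: 5 primary iodide; 6 chloroacetaldehyde dimethyl acetal
Product: 8 triethyl{[(5R)-1-methoxy-5,9-dimethyldec-8-en-1-yn-5-yl]oxy}silane, via lithium methoxyacetylide 7 (not isolated)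
Conditions: 6 (2.5 equiv), LiNEt2 (7.5 equiv, from Et2NH and n-BuLi), THF, −78 → 0 °C; then 5, DMPU, −78 °C → rt; work-up at pH ≥ 7
Reagents that add atoms: lithium diethylamide, [Li]N(CC)CC (lithium is kept only in 7)
Why: Three equivalents of amide base strip methanol and HCl from the chloroacetal and deprotonate the resulting methoxyacetylene (the standard in-situ access to alkoxyacetylides, which avoids handling the volatile alkyne), and the acetylide is then alkylated by the unhindered primary iodide in an SN2 reaction promoted by the dipolar cosolvent.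

**Step 5**
Reactants: 8 silyl-protected ynol ether
Product: 9 (5R)-1-methoxy-5,9-dimethyldec-8-en-1-yn-5-ol
Conditions: Bu4NF (1 M in THF), rt → 40 °C; pH 7 buffer; Et3N-deactivated silica
Reagents that add atoms: none
Why: Fluoride-induced desilylation is basic rather than acidic, so the acid-labile ynol ether survives and the tertiary alcohol is released with its C–O bond intact.

**Step 6**
Reactants: 10 3-[(tert-butyldimethylsilyl)oxy]propanal; 11 diethyl mesoxalate (diethyl 2-oxopropanedioate)
Product: 12 diethyl 2-{1-[(tert-butyldimethylsilyl)oxy]-3-oxopropan-2-yl}-2-hydroxypropanedioate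
Conditions: L-proline (0.3 equiv), CH2Cl2, rt
Reagents that add atoms: none
Why: Enamine-catalysed (proline) cross-aldol addition: the aldehyde is the only enolisable partner and the central carbonyl of the mesoxalate is the most electrophilic acceptor, so C4–C5 of the later diazine is formed cleanly; the new stereocentre is not controlled because it is erased on aromatisation in step 7.

**Step 7**
Reactants: 12 aldol adduct
Product: 15 ethyl 5-{[(tert-butyldimethylsilyl)oxy]methyl}-3-oxo-2,3-dihydropyridazine-4-carboxylate, via aldehyde hydrazone 13 (not isolated), via 4-hydroxy-4,5-dihydropyridazinone 14 (not isolated)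
Conditions: N2H4·H2O (1.0 equiv), EtOH, 0 °C → rt; then AcOH (2 equiv), 60 °C
Reagents that add atoms: hydrazine hydrate, NN.O
Why: Classical pyridazinone synthesis from a γ-oxo ester and hydrazine: the hydrazone forms at the aldehyde (future C6–H), its NH2 acylates one ester in a six-membered lactamisation, and mild acid removes water across C4–C5 with aromatisation as driving force, which places the silyloxymethyl group at C5 without regiochemical ambiguity.

**Step 8**
Reactants: 15 pyridazinone ester
Product: 16 ethyl 3-chloro-5-{[(tert-butyldimethylsilyl)oxy]methyl}pyridazine-4-carboxylate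
Conditions: POCl3 (2 equiv), i-Pr2NEt (2 equiv), toluene, 80 °C
Reagents that add atoms: phosphoryl chloride, O=P(Cl)(Cl)Cl
Why: Deoxychlorination of a diazinone with POCl3 (O-phosphorylation, then addition–elimination by chloride) is the standard route to 3-chloropyridazines, and the tertiary amine captures the acid so that the primary silyl ether is not cleaved.

**Step 9**
Reactants: 9 tertiary alcohol; 16 chloropyridazine ester
Product: 18 ethyl 5-{[(tert-butyldimethylsilyl)oxy]methyl}-3-{[(5R)-1-methoxy-5,9-dimethyldec-8-en-1-yn-5-yl]oxy}pyridazine-4-carboxylate, via potassium alkoxide 17 (not isolated)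
Conditions: KN(SiMe3)2 (1.0 equiv), THF, −78 °C; then 16, −78 → 0 °C; neutral work-up
Reagents that add atoms: potassium bis(trimethylsilyl)amide, [K+].C[Si](C)(C)[N-][Si](C)(C)C (potassium is kept only in 17)
Why: Nucleophilic aromatic substitution (addition–elimination): C3 is activated by the adjacent ring nitrogen and the ortho ester, tertiary alkoxides are known to displace chloride from such chlorodiazines, the ester is shielded by its two ortho neighbours, and the C–O bond of the alcohol is not involved, so the configuration is retained.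

**Step 10**
Reactants: 18 pyridazinyl ether with tethered methoxyalkyne
Product: 20 ethyl (2R)-7-{[(tert-butyldimethylsilyl)oxy]methyl}-5-methoxy-2-methyl-2-(4-methylpent-3-en-1-yl)-3,4-dihydro-2H-chromene-8-carboxylate, via diazabicyclo[2.2.2]octatriene 19 (not isolated)
Conditions: PhCl (0.01 M, degassed), 2,6-di-tert-butyl-4-methylpyridine (0.2 equiv), 120–130 °C, sealed base-washed glass, Ar
Reagents that add atoms: none
Why: On heating, the LUMO of the ester-bearing diazine (diene carbons C3–C4–C5–C6) meets the HOMO of the donor-substituted alkyne, asynchronous but concerted bonding at C3 and C6 gives the N=N-bridged bicycle 19, and this ejects dinitrogen at once in a retro-[4+2] step that makes the process irreversible. The closest known reaction type is the thermal intramolecular inverse-electron-demand Diels–Alder reaction of 3-(alkynyloxy)pyridazines bearing an acceptor at C4, which furnishes dihydrobenzofurans and chromans, and ynol ethers and ynamines are established dienophiles for electron-poor azines. Mode of closure: the dihydropyran ring arises as the six-membered, tether-containing ring the moment the inner alkyne carbon (C4a) bonds to diazine C3 (C8a), giving a fused and not a bridged product, while the benzene ring is assembled from the four diazine carbons and the two alkyne carbons and is aromatised by the N2 extrusion. No stereocentre is created, since the bridgehead centres of 19 disappear with N2 and no bond to C2 is made or broken, so the linalool configuration is carried through. Regiochemistry is dictated by the short tether and agrees with the polar bias (the nucleophilic alkyne carbon β to OMe attacks C3 next to the ester), and the equally tethered prenyl alkene cannot compete because it is far less electron-rich and would have to bond through its fully substituted carbon. The rate contest with retro-ene or acid-induced loss of the tertiary alkyl group is addressed by the ester/donor-alkyne pairing and the gem-disubstituted C2, which keep the temperature moderate, by the hindered pyridine base and base-washed glass, and by the methyl ynol ether, which has no β-hydrogen through which it could collapse to a ketene.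

**Step 11**
Reactants: 20 chroman ester
Product: 21 ethyl (2S)-7-{[(tert-butyldimethylsilyl)oxy]methyl}-2-[2-(3,3-dimethyloxiran-2-yl)ethyl]-5-methoxy-2-methylchroman-8-carboxylate (both oxirane epimers)
Conditions: mCPBA (1.1 equiv), CH2Cl2, 0 °C
Reagents that add atoms: 3-chloroperoxybenzoic acid, OOC(=O)c1cccc(Cl)c1
Why: Prilezhaev epoxidation picks the only nucleophilic C=C bond; the face is not controlled, which is harmless because the new stereocentre is destroyed in step 12.

**Step 12**
Reactants: 21 epoxide
Product: 24 ethyl (2S)-7-{[(tert-butyldimethylsilyl)oxy]methyl}-2-[(2E)-4-hydroxy-4-methylpent-2-en-1-yl]-5-methoxy-2-methylchroman-8-carboxylate, via β-hydroxy selenide 22 (not isolated), via selenoxide 23 (not isolated)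
Conditions: (PhSe)2 (0.6 equiv), NaBH4 (1.3 equiv), EtOH, rt → 78 °C; then THF, 30% H2O2, 0 °C → rt
Reagents that add atoms: diphenyl diselenide, c1ccc(cc1)[Se][Se]c1ccccc1 (selenium is kept only in 22 and 23); hydrogen peroxide, OO (oxygen is kept only in 23)
Why: Selenolate opening of the epoxide at its less hindered secondary carbon (SN2) followed by selenoxide syn-elimination, which can only run away from the hydrogen-free carbinol carbon, is the established regiospecific transposition of a trisubstituted epoxide to the (E)-configured tertiary allylic alcohol, unlike the singlet-oxygen ene reaction, which gives regioisomers.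

**Step 13**
Reactants: 24 allylic alcohol ester
Product: 25 (3E)-5-[(2S)-7-{[(tert-butyldimethylsilyl)oxy]methyl}-8-(hydroxymethyl)-5-methoxy-2-methylchroman-2-yl]-2-methylpent-3-en-2-ol
Conditions: i-Bu2AlH (4 equiv), CH2Cl2, −78 → 0 °C; aq. potassium sodium tartrate
Reagents that add atoms: none
Why: Hydride reduction of the aryl ester to the benzylic alcohol with i-Bu2AlH; the low temperature and the weakly nucleophilic aluminium alkoxide should suppress migration of the neighbouring silyl group, and alkene, silyl ether and aryl ethers are inert.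

**Step 14**
Reactants: 25 diol
Product: 27 (2S)-7-{[(tert-butyldimethylsilyl)oxy]methyl}-5-methoxy-2-methyl-2-(4-methyl-2-oxopent-3-en-1-yl)chroman-8-carbaldehyde, via hydroxy aldehyde 26 (not isolated)
Conditions: pyridinium chlorochromate [C5H5NH][CrO3Cl] (5 equiv), Celite, CH2Cl2, rt
Reagents that add atoms: pyridinium chlorochromate, [O-][Cr](=O)(=O)Cl.c1cc[nH+]cc1 (delivers the ketone oxygen at C2′ in the [3,3] shift)
Why: Chromate oxidation does two jobs: the primary benzylic alcohol goes to the aldehyde, and the tertiary allylic alcohol undergoes the Babler–Dauben oxidative transposition (chromate ester, [3,3] shift to C2′, oxidation of the secondary chromate) to the β,β-dimethyl enone, without touching C2.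

**Step 15**
Reactants: 27 silyl-protected aldehyde enone
Product: 28 (2S)-7-(hydroxymethyl)-5-methoxy-2-methyl-2-(4-methyl-2-oxopent-3-en-1-yl)chroman-8-carbaldehyde
Conditions: HF·pyridine, pyridine, THF, 0 °C → rt
Reagents that add atoms: none
Why: Fluoride-mediated cleavage of a primary silyl ether under mildly acidic, buffered conditions avoids the basic medium in which the β-aryloxy ketone could open by a retro-oxa-Michael reaction and racemise C2.

**Step 16**
Reactants: 28 hydroxy aldehyde; 29 palmitoyl chloride
Product: 30 [(2S)-8-formyl-5-methoxy-2-methyl-2-(4-methyl-2-oxopent-3-en-1-yl)chroman-7-yl]methyl hexadecanoate (target)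
Conditions: 29 (1.2 equiv), pyridine (3 equiv), 4-(dimethylamino)pyridine (0.05 equiv), CH2Cl2, 0 °C
Reagents that add atoms: none
Why: Acylation of the primary alcohol with an acid chloride under nucleophilic catalysis; the doubly donor-substituted aldehyde has little tendency to hold the alcohol as a lactol, and pyridine is too weak a base to trigger β-elimination of the aryloxide.

**Compound list**

1 | (R)-(−)-linalool | O[C@](C)(CCC=C(C)C)C=C | starting material
2 | triethyl{[(3R)-3,7-dimethylocta-1,6-dien-3-yl]oxy}silane | CC[Si](CC)(CC)O[C@](C)(CCC=C(C)C)C=C | intermediate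
3 | 9-[(3S)-3,7-dimethyl-3-(triethylsilyloxy)oct-6-en-1-yl]-9-borabicyclo[3.3.1]nonane | CC[Si](CC)(CC)O[C@](C)(CCC=C(C)C)CCB1C2CCCC1CCC2 | intermediate
4 | (3R)-3,7-dimethyl-3-(triethylsilyloxy)oct-6-en-1-ol | CC[Si](CC)(CC)O[C@](C)(CCC=C(C)C)CCO | intermediate
5 | triethyl{[(3R)-1-iodo-3,7-dimethyloct-6-en-3-yl]oxy}silane | CC[Si](CC)(CC)O[C@](C)(CCC=C(C)C)CCI | intermediate
6 | chloroacetaldehyde dimethyl acetal | COC(CCl)OC | starting material
7 | lithium methoxyacetylide | [Li]C#COC | intermediate
8 | triethyl{[(5R)-1-methoxy-5,9-dimethyldec-8-en-1-yn-5-yl]oxy}silane | CC[Si](CC)(CC)O[C@](C)(CCC=C(C)C)CCC#COC | intermediate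
9 | (5R)-1-methoxy-5,9-dimethyldec-8-en-1-yn-5-ol | O[C@](C)(CCC=C(C)C)CCC#COC | intermediate
10 | 3-[(tert-butyldimethylsilyl)oxy]propanal | O=CCCO[Si](C)(C)C(C)(C)C | starting material
11 | diethyl mesoxalate | CCOC(=O)C(=O)C(=O)OCC | starting material
12 | diethyl 2-{1-[(tert-butyldimethylsilyl)oxy]-3-oxopropan-2-yl}-2-hydroxypropanedioate | CCOC(=O)C(O)(C(=O)OCC)C(C=O)CO[Si](C)(C)C(C)(C)C | intermediate
13 | hydrazone of 12 | CCOC(=O)C(O)(C(=O)OCC)C(C=NN)CO[Si](C)(C)C(C)(C)C | intermediate
14 | ethyl 5-{[(tert-butyldimethylsilyl)oxy]methyl}-4-hydroxy-3-oxo-2,3,4,5-tetrahydropyridazine-4-carboxylate | CCOC(=O)C1(O)C(CO[Si](C)(C)C(C)(C)C)C=NNC1=O | intermediate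
15 | ethyl 5-{[(tert-butyldimethylsilyl)oxy]methyl}-3-oxo-2,3-dihydropyridazine-4-carboxylate | CCOC(=O)c1c(CO[Si](C)(C)C(C)(C)C)cn[nH]c1=O | intermediate
16 | ethyl 3-chloro-5-{[(tert-butyldimethylsilyl)oxy]methyl}pyridazine-4-carboxylate | CCOC(=O)c1c(CO[Si](C)(C)C(C)(C)C)cnnc1Cl | intermediate
17 | potassium (5R)-1-methoxy-5,9-dimethyldec-8-en-1-yn-5-olate | [K+].[O-][C@](C)(CCC=C(C)C)CCC#COC | intermediate
18 | ethyl 5-{[(tert-butyldimethylsilyl)oxy]methyl}-3-{[(5R)-1-methoxy-5,9-dimethyldec-8-en-1-yn-5-yl]oxy}pyridazine-4-carboxylate (key-step precursor) | CCOC(=O)c1c(CO[Si](C)(C)C(C)(C)C)cnnc1O[C@](C)(CCC=C(C)C)CCC#COC | intermediate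
19 | pyran-fused 2,3-diazabicyclo[2.2.2]octa-2,5,7-triene cycloadduct (bridgeheads undefined) | CCOC(=O)C1=C(CO[Si](C)(C)C(C)(C)C)C2N=NC13O[C@](C)(CCC=C(C)C)CCC3=C2OC | intermediate
20 | ethyl (2R)-7-{[(tert-butyldimethylsilyl)oxy]methyl}-5-methoxy-2-methyl-2-(4-methylpent-3-en-1-yl)chroman-8-carboxylate (key-step product) | CCOC(=O)c1c(CO[Si](C)(C)C(C)(C)C)cc(OC)c2c1O[C@](C)(CCC=C(C)C)CC2 | intermediate
21 | side-chain epoxide of 20, (2S), both oxirane epimers | CCOC(=O)c1c(CO[Si](C)(C)C(C)(C)C)cc(OC)c2c1O[C@](C)(CCC1OC1(C)C)CC2 | intermediate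
22 | (2S)-2-[4-hydroxy-4-methyl-3-(phenylselanyl)pentyl]chroman ester | CCOC(=O)c1c(CO[Si](C)(C)C(C)(C)C)cc(OC)c2c1O[C@](C)(CCC([Se]c1ccccc1)C(C)(C)O)CC2 | intermediate
23 | selenoxide of 22 | CCOC(=O)c1c(CO[Si](C)(C)C(C)(C)C)cc(OC)c2c1O[C@](C)(CCC([Se](=O)c1ccccc1)C(C)(C)O)CC2 | intermediate
24 | ethyl (2S)-7-{[(tert-butyldimethylsilyl)oxy]methyl}-2-[(2E)-4-hydroxy-4-methylpent-2-en-1-yl]-5-methoxy-2-methylchroman-8-carboxylate | CCOC(=O)c1c(CO[Si](C)(C)C(C)(C)C)cc(OC)c2c1O[C@](C)(C/C=C/C(C)(C)O)CC2 | intermediate
25 | (2S)-8-(hydroxymethyl) diol | OCc1c(CO[Si](C)(C)C(C)(C)C)cc(OC)c2c1O[C@](C)(C/C=C/C(C)(C)O)CC2 | intermediate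
26 | (2S)-7-{[(tert-butyldimethylsilyl)oxy]methyl}-2-[(2E)-4-hydroxy-4-methylpent-2-en-1-yl]-5-methoxy-2-methylchroman-8-carbaldehyde | O=Cc1c(CO[Si](C)(C)C(C)(C)C)cc(OC)c2c1O[C@](C)(C/C=C/C(C)(C)O)CC2 | intermediate
27 | (2S)-7-{[(tert-butyldimethylsilyl)oxy]methyl}-5-methoxy-2-methyl-2-(4-methyl-2-oxopent-3-en-1-yl)chroman-8-carbaldehyde | O=Cc1c(CO[Si](C)(C)C(C)(C)C)cc(OC)c2c1O[C@](C)(CC(=O)C=C(C)C)CC2 | intermediate
28 | (2S)-7-(hydroxymethyl)-5-methoxy-2-methyl-2-(4-methyl-2-oxopent-3-en-1-yl)chroman-8-carbaldehyde | O=Cc1c(CO)cc(OC)c2c1O[C@](C)(CC(=O)C=C(C)C)CC2 | intermediate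
29 | palmitoyl chloride | CCCCCCCCCCCCCCCC(=O)Cl | starting material
30 | [(2S)-8-formyl-5-methoxy-2-methyl-2-(4-methyl-2-oxopent-3-en-1-yl)chroman-7-yl]methyl hexadecanoate | CCCCCCCCCCCCCCCC(=O)OCc1cc(OC)c2c(c1C=O)O[C@](C)(CC(=O)C=C(C)C)CC2 | target

**Total step count:** 16. **Longest linear sequence:** 13 (steps 1–5 and 9–16); steps 6–8 form the convergent diazine branch.

**Steps most likely to fail**

**Step 10.** The tertiary pyridazinyl ether may fragment by retro-ene or acid-triggered loss of the alkyl group. The ynol ether may also be hydrated or oligomerise before the cycloaddition sets in. The ester is flanked on both sides and may be twisted, so it could activate the diazine less than expected.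

Fallback: the benzene ring is bought and only the pyran is closed, by an intramolecular SNAr that again leaves the C2–O bond untouched. It sets out from 1 and rejoins the route at 20.
- (3-Fluoro-5-methoxyphenyl)methanol F1 is silylated (t-BuMe2SiCl, imidazole) to silyl ether F2.
- Lithiation between F and OMe (s-BuLi, THF, −78 °C) and quenching with BrCCl2CCl2Br gives aryl bromide F3.
- Fluorine-directed lithiation at the remaining position ortho to fluorine (LiN(i-Pr)2, −78 °C) and ClCO2Et gives benzoate F4.
- Linalool 1 is hydroborated with 9-BBN-H (2.2 equiv) to borane F5. This is coupled in the same flask with F4 (B-alkyl Suzuki–Miyaura coupling, PdCl2(dppf), K3PO4, THF–DMF–H2O) to tertiary alcohol F6.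
- KN(SiMe3)2 in THF then displaces the fluoride ortho to the ester and gives 20.

**Step 9.** The hindered alkoxide may add to the ester carbonyl, an acyl transfer in which the released ethoxide then consumes the chlorodiazine. It may also substitute too slowly.

Fallback: the leaving group is exchanged before the coupling. It sets out from 16 and rejoins at 18. PhSO2Na in DMF at rt converts 16 by sulfinate SNAr into sulfone F7. Hard alkoxides displace a heteroaryl sulfone much more readily than chloride. Alkoxide 17 can therefore be added at −78 °C, where carbonyl attack is frozen out, to give 18.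

**Step 14.** The tertiary allylic alcohol may ionise and dehydrate in the acidic chromium medium. The transposition may also stall after the fast benzylic oxidation.

Fallback: the three events are separated under nearly neutral conditions. It sets out from 25 and rejoins at 27.
- MnO2 in CH2Cl2 oxidises only the benzylic alcohol and gives 26, now isolated.
- Catalytic Ph3SiOReO3 in Et2O (−30 → 0 °C) effects the 1,3-transposition of the hydroxyl group to secondary allylic alcohol F8 (both carbinol epimers).
- Dess–Martin periodinane in CH2Cl2 then gives 27.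

**Further compounds**

F1 | step 10 | (3-fluoro-5-methoxyphenyl)methanol (purchased) | COc1cc(F)cc(CO)c1
F2 | step 10 | tert-butyl[(3-fluoro-5-methoxybenzyl)oxy]dimethylsilane | COc1cc(F)cc(CO[Si](C)(C)C(C)(C)C)c1
F3 | step 10 | [(4-bromo-3-fluoro-5-methoxybenzyl)oxy](tert-butyl)dimethylsilane | COc1cc(CO[Si](C)(C)C(C)(C)C)cc(F)c1Br
F4 | step 10 | ethyl 3-bromo-6-{[(tert-butyldimethylsilyl)oxy]methyl}-2-fluoro-4-methoxybenzoate | CCOC(=O)c1c(CO[Si](C)(C)C(C)(C)C)cc(OC)c(Br)c1F
F5 | step 10 | (3S)-1-(9-borabicyclo[3.3.1]nonan-9-yl)-3,7-dimethyloct-6-en-3-ol | O[C@](C)(CCC=C(C)C)CCB1C2CCCC1CCC2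
F6 | step 10 | ethyl 6-{[(tert-butyldimethylsilyl)oxy]methyl}-2-fluoro-3-[(3R)-3-hydroxy-3,7-dimethyloct-6-en-1-yl]-4-methoxybenzoate | O[C@](C)(CCC=C(C)C)CCc1c(F)c(C(=O)OCC)c(CO[Si](C)(C)C(C)(C)C)cc1OC
F7 | step 9 | ethyl 5-{[(tert-butyldimethylsilyl)oxy]methyl}-3-(phenylsulfonyl)pyridazine-4-carboxylate | CCOC(=O)c1c(CO[Si](C)(C)C(C)(C)C)cnnc1S(=O)(=O)c1ccccc1
F8 | step 14 | (2S)-7-{[(tert-butyldimethylsilyl)oxy]methyl}-2-(2-hydroxy-4-methylpent-3-en-1-yl)-5-methoxy-2-methylchroman-8-carbaldehyde | O=Cc1c(CO[Si](C)(C)C(C)(C)C)cc(OC)c2c1O[C@](C)(CC(O)C=C(C)C)CC2
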